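The nucleophile has two jobs in these flasks: it attacks the electrophile, and it catches the acid which that attack sets free. How long it keeps the acid tells me what each turnover costs.

- blue: electrophile 0.80 M; nucleophile 3.00 equiv; free base 1.00 equiv; protic impurity 0.0800 M; time 80 min
- red: electrophile 0.80 M; nucleophile 3.00 equiv; free base 1.50 equiv; protic impurity 0.0800 M; time 80 min

    electrophile + nucleophile → acid set free + target (k1 = 0.0036 M⁻¹ min⁻¹)
    nucleophile + acid set free ⇌ protonated nucleophile, settled at all times (K2 = 230 M⁻¹)
    acid set free + free base ⇌ salt of the base (K3 = 12000 M⁻¹, k3 = 1.6 M⁻¹ min⁻¹)
    crystals ⇌ target, rate k4*(cs4 - [target]) while solid is left; crystals form when [target] > cs4 (cs4 = 0.67 M, k4 = 3.7 min⁻¹)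
    protic impurity + free base → quenched reagent (k5 = 2.5 M⁻¹ min⁻¹)

- target is meant together with its crystals
- solid, in amounts per volume of the solution: crystals
- run time (blue): 80 min

- part of the electrophile that has reacted at the end, blue
- part of the electrophile that has reacted at the end, red
- what raising the equivalents of free base from its lowest to its highest value here does to the part of the electrophile that has reacted (changes below 5 percentage points count as none) (it falls / no change / it rises)

I ask first for the end state. In blue the free base outbids the nucleophile for acid, 9600 against 550 (each equilibrium constant times its partner's starting concentration), so at balance the acid belongs to the base. Then I ask how fast it gets there. The protic impurity takes its bite of base first, with a half-life of 0.35 min, and leaves 0.720 M of free base in blue. From then on, acid resting on the nucleophile reaches the base through the little that stands free. Protonated nucleophile, the resting state of the acid, therefore drains on a time equal to the nucleophile's equilibrium constant times [nucleophile], divided by the base's forward rate constant times [free base]. With charged amounts that gives 479 min in blue and 308 min in red. This is the hand-over time.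

Both exceed the run of 80 min, so I let each electrophile cost two nucleophiles, whatever the base loading. The curve of target starts with a slope of 0.00691 M min⁻¹. It then bends as both partners run down, and on my reckoning each electrophile used takes two nucleophiles with it. The ratio of the two obeys a simple law: the excess of nucleophile over twice the electrophile stays constant, and in 80 min it gives a growth factor of 1.26. That yields 43.7 % reacted in both flasks. The charge covers the double cost, so the curve has no early plateau and is still climbing when the run stops. The target then stands at 0.350 M, below its solubility of 0.67 M, so I expect no crystals.

The forecast gives 44.2 % for blue, 44.5 % for red and no change, on the ground that “the free base takes it back too slowly to matter”. The simulation gives 43.9 % for blue and 44.0 % for red, a shift of 0.1 percentage points, so no change.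

In blue the run lasts 0.167 of a hand-over time. At 80.0 min the protonated nucleophile stands at 0.312 M and the salt of the base at 0.0383 M, and the salt's turnover reaches its halfway mark at 54.7 min, later than the 31.1 min of the attack on the electrophile. Blue read at 2.5 h has run 0.313 of a hand-over time, still under one, so the double cost gives 61.8 % reacted; the simulation gives 62.6 %.

(All constants were drawn at random within sensible limits; the flask was simulated.)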